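The route rests on closing the pyran ring (ring C) by the aryl ether bond O1–C8a through an aryne. C8a of ring A is meta to both oxygens (C5, C7) and cannot be halogenated directly, whereas C8 is brominated with ease. An open-chain (R)-2,3-diarylpropan-1-ol carrying bromine at C8 is therefore treated with a lithium amide: the C8≡C8a aryne forms, and the tethered alkoxide adds at C8a, guided by the tether and the C7 oxygen beside the triple bond, while C8 takes up hydrogen. The C3 stereocentre comes from an Evans benzylation that joins the two aryl fragments; the prenyl group is installed early by directed ortho-metalation.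

Key step: step 11

Remark: C3 of the target is R (CIP order C2 > C1' > C4 > H); compound 1 is assumed to be a catalogue chemical.

Step 1
Reactants: 1 5-bromo-4-hydroxy-2-methoxybenzaldehyde
Product: 2 5-bromo-2-methoxy-4-(methoxymethoxy)benzaldehyde
Conditions: MOMCl, i-Pr2NEt, CH2Cl2, 0 °C to rt
Reagents that add atoms: chloromethyl methyl ether (MOMCl), COCCl
Why: Williamson-type O-alkylation of the phenol with the α-chloro ether should give the MOM ether, which withstands the hydride, enolate and amide-base steps ahead and whose oxygen later sits beside the aryne.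

Step 2
Reactants: 2 5-bromo-2-methoxy-4-(methoxymethoxy)benzaldehyde
Product: 3 [5-bromo-2-methoxy-4-(methoxymethoxy)phenyl]methanol
Conditions: NaBH4, MeOH, 0 °C
Reagents that add atoms: none
Why: Borohydride reduction of the aryl aldehyde is chemoselective and should leave the aryl bromide and the acetal untouched.

Step 3
Reactants: 3 [5-bromo-2-methoxy-4-(methoxymethoxy)phenyl]methanol
Product: 4 1-bromo-5-(bromomethyl)-4-methoxy-2-(methoxymethoxy)benzene
Conditions: CBr4, PPh3, CH2Cl2, 0 °C; used at once
Reagents that add atoms: carbon tetrabromide, BrC(Br)(Br)Br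
Why: The Appel reaction converts the benzylic alcohol into the bromide under neutral conditions, so no acid reaches the MOM ether; the electron-rich bromide is not stored.

Step 4
Reactants: 5 3-methoxyphenol
Product: 6 1-methoxy-3-(methoxymethoxy)benzene
Conditions: MOMCl, i-Pr2NEt, CH2Cl2, 0 °C to rt
Reagents that add atoms: chloromethyl methyl ether (MOMCl), COCCl
Why: The same Williamson-type MOM protection installs the stronger of the two oxygen directing groups needed for the two metalations that follow.

Step 5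
Reactants: 6 1-methoxy-3-(methoxymethoxy)benzene; 7 prenyl bromide (1-bromo-3-methylbut-2-ene)
Product: 9 1-methoxy-3-(methoxymethoxy)-2-(3-methylbut-2-en-1-yl)benzene, via aryllithium 8 (not isolated)
Conditions: n-BuLi, THF, 0 °C to rt; then CuI (10 mol %), prenyl bromide, −78 °C to rt
Reagents that add atoms: none
Why: Directed ortho-metalation should occur at the carbon flanked by both oxygen directing groups, and copper-catalysed coupling of aryllithium 8 with the primary allylic bromide proceeds in SN2 fashion to give the linear prenyl arene.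

Step 6
Reactants: 9 1-methoxy-3-(methoxymethoxy)-2-(3-methylbut-2-en-1-yl)benzene; 10 oxirane (ethylene oxide)
Product: 12 2-[4-methoxy-2-(methoxymethoxy)-3-(3-methylbut-2-en-1-yl)phenyl]ethan-1-ol, via aryllithium 11 (not isolated)
Conditions: n-BuLi, TMEDA, Et2O, 0 °C; then oxirane, −78 °C to rt; aq NH4Cl
Reagents that add atoms: none
Why: A second directed ortho-metalation should take place at the only free position beside the stronger OMOM director, and aryllithium 11 opens the epoxide by SN2 attack to give the 2-arylethanol.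

Step 7
Reactants: 12 2-[4-methoxy-2-(methoxymethoxy)-3-(3-methylbut-2-en-1-yl)phenyl]ethan-1-ol
Product: 14 2-[4-methoxy-2-(methoxymethoxy)-3-(3-methylbut-2-en-1-yl)phenyl]acetic acid, via aldehyde 13 (not isolated)
Conditions: TEMPO (20 mol %), PhI(OAc)2 (2.2 equiv), MeCN/H2O 1:1, rt
Reagents that add atoms: water, O
Why: The oxoammonium (TEMPO-catalysed) oxidation takes the primary alcohol through aldehyde 13 and its hydrate to the acid under conditions that should spare the trisubstituted alkene and the acetal.

Step 8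
Reactants: 14 2-[4-methoxy-2-(methoxymethoxy)-3-(3-methylbut-2-en-1-yl)phenyl]acetic acid; 15 (R)-4-benzyl-1,3-oxazolidin-2-one
Product: 17 (R)-4-benzyl-3-{2-[4-methoxy-2-(methoxymethoxy)-3-(3-methylbut-2-en-1-yl)phenyl]acetyl}-1,3-oxazolidin-2-one, via mixed anhydride 16 (not isolated)
Conditions: t-BuCOCl, Et3N, THF, −20 °C; then LiCl, 15, −20 °C to rt
Reagents that add atoms: none
Why: N-Acylation of the oxazolidinone through the mixed pivalic anhydride with LiCl and Et3N is the standard mild entry to Evans imides of arylacetic acids.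

Step 9
Reactants: 17 (R)-4-benzyl-3-{2-[4-methoxy-2-(methoxymethoxy)-3-(3-methylbut-2-en-1-yl)phenyl]acetyl}-1,3-oxazolidin-2-one; 4 1-bromo-5-(bromomethyl)-4-methoxy-2-(methoxymethoxy)benzene
Product: 19 (R)-4-benzyl-3-{(2R)-3-[5-bromo-2-methoxy-4-(methoxymethoxy)phenyl]-2-[4-methoxy-2-(methoxymethoxy)-3-(3-methylbut-2-en-1-yl)phenyl]propanoyl}-1,3-oxazolidin-2-one, via sodium enolate 18 (not isolated)
Conditions: NaN(SiMe3)2, THF, −78 °C; then 4, −78 to −40 °C
Reagents that add atoms: none
Why: Evans asymmetric alkylation: the chelated Z sodium enolate 18 is shielded on one face by the benzyl group of the R auxiliary, so the benzylic bromide should enter from the opposite face and set the new α-centre as R (priorities C=O > aryl > CH2Ar).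

Step 10
Reactants: 19 (R)-4-benzyl-3-{(2R)-3-[5-bromo-2-methoxy-4-(methoxymethoxy)phenyl]-2-[4-methoxy-2-(methoxymethoxy)-3-(3-methylbut-2-en-1-yl)phenyl]propanoyl}-1,3-oxazolidin-2-one
Product: 20 (2R)-3-[5-bromo-2-methoxy-4-(methoxymethoxy)phenyl]-2-[4-methoxy-2-(methoxymethoxy)-3-(3-methylbut-2-en-1-yl)phenyl]propan-1-ol
Conditions: LiBH4, MeOH (1 equiv), Et2O, 0 °C
Reagents that add atoms: none
Why: Reductive cleavage of the imide by LiBH4 at the exocyclic carbonyl should free the primary alcohol and the auxiliary without touching the α-stereocentre (still R), the aryl bromide or the alkene.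

Step 11
Reactants: 20 (2R)-3-[5-bromo-2-methoxy-4-(methoxymethoxy)phenyl]-2-[4-methoxy-2-(methoxymethoxy)-3-(3-methylbut-2-en-1-yl)phenyl]propan-1-ol
Product: 23 (3R)-5-methoxy-7-(methoxymethoxy)-3-[4-methoxy-2-(methoxymethoxy)-3-(3-methylbut-2-en-1-yl)phenyl]chromane, via aryne 21 (not isolated), via aryllithium 22 (not isolated)
Conditions: LiN(i-Pr)2 (3.5 equiv), THF, −78 to −20 °C; then aq NH4Cl
Reagents that add atoms: none
Why: LiN(i-Pr)2 first makes the lithium alkoxide and then removes C8a–H, the only hydrogen ortho to bromine (the other neighbour of C8 is C7–OMOM), so that loss of LiBr can give only the C8≡C8a aryne 21; the tethered alkoxide adds to C8a and the C8 aryllithium 22 is protonated by diisopropylamine or on quench. The closest known reaction type is the base-induced benzyne cyclization, a cine substitution of an aryl halide by a tethered alkoxide that has been used to close dihydrobenzofuran and chroman rings. The pyran ring (ring C) closes in 6-exo-dig fashion onto the in-plane aryne bond, whereas addition at C8 would need a meta-bridged ring and cannot compete. No stereocentre is formed, and the C3 centre set in step 9 carries no proton acidic enough for the amide base, so its R configuration should persist. The required regioselectivity is secured twice, by the tether and by the C7 oxygen beside the triple bond, whose inductive pull favours attack at the remote aryne carbon C8a and stabilises the carbanion developing at C8. Chemoselectivity over capture of the aryne by the amine relies on the intramolecular alkoxide addition being faster at low temperature.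

Step 12
Reactants: 23 (3R)-5-methoxy-7-(methoxymethoxy)-3-[4-methoxy-2-(methoxymethoxy)-3-(3-methylbut-2-en-1-yl)phenyl]chromane
Product: 24 (3R)-3-[2-hydroxy-4-methoxy-3-(3-methylbut-2-en-1-yl)phenyl]-5-methoxychroman-7-ol
Conditions: 3 M aq HCl, MeOH, rt to 40 °C
Reagents that add atoms: none
Why: Acid-catalysed acetal cleavage (methanolysis) removes both MOM groups, and dilute acid near room temperature is mild enough that the freed 2'-hydroxyl should not add to the neighbouring prenyl double bond.

Compound list
1 | 5-bromo-4-hydroxy-2-methoxybenzaldehyde | COc1cc(O)c(Br)cc1C=O | starting material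
2 | 5-bromo-2-methoxy-4-(methoxymethoxy)benzaldehyde | COCOc1cc(OC)c(C=O)cc1Br | intermediate
3 | [5-bromo-2-methoxy-4-(methoxymethoxy)phenyl]methanol | COCOc1cc(OC)c(CO)cc1Br | intermediate
4 | 1-bromo-5-(bromomethyl)-4-methoxy-2-(methoxymethoxy)benzene | COCOc1cc(OC)c(CBr)cc1Br | intermediate
5 | 3-methoxyphenol | COc1cccc(O)c1 | starting material
6 | 1-methoxy-3-(methoxymethoxy)benzene | COCOc1cccc(OC)c1 | intermediate
7 | prenyl bromide (1-bromo-3-methylbut-2-ene) | CC(C)=CCBr | starting material
8 | [2-methoxy-6-(methoxymethoxy)phenyl]lithium (formed in the flask) | COCOc1cccc(OC)c1[Li] | intermediate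
9 | 1-methoxy-3-(methoxymethoxy)-2-(3-methylbut-2-en-1-yl)benzene | COCOc1cccc(OC)c1CC=C(C)C | intermediate
10 | oxirane (ethylene oxide) | C1CO1 | starting material
11 | [4-methoxy-2-(methoxymethoxy)-3-(3-methylbut-2-en-1-yl)phenyl]lithium (formed in the flask) | COCOc1c([Li])ccc(OC)c1CC=C(C)C | intermediate
12 | 2-[4-methoxy-2-(methoxymethoxy)-3-(3-methylbut-2-en-1-yl)phenyl]ethan-1-ol | COCOc1c(CCO)ccc(OC)c1CC=C(C)C | intermediate
13 | 2-[4-methoxy-2-(methoxymethoxy)-3-(3-methylbut-2-en-1-yl)phenyl]acetaldehyde (formed in the flask) | COCOc1c(CC=O)ccc(OC)c1CC=C(C)C | intermediate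
14 | 2-[4-methoxy-2-(methoxymethoxy)-3-(3-methylbut-2-en-1-yl)phenyl]acetic acid | COCOc1c(CC(=O)O)ccc(OC)c1CC=C(C)C | intermediate
15 | (R)-4-benzyl-1,3-oxazolidin-2-one | O=C1N[C@H](Cc2ccccc2)CO1 | starting material
16 | mixed anhydride of 14 with pivalic acid (formed in the flask) | COCOc1c(CC(=O)OC(=O)C(C)(C)C)ccc(OC)c1CC=C(C)C | intermediate
17 | (R)-4-benzyl-3-{2-[4-methoxy-2-(methoxymethoxy)-3-(3-methylbut-2-en-1-yl)phenyl]acetyl}-1,3-oxazolidin-2-one | COCOc1c(CC(=O)N2[C@H](Cc3ccccc3)COC2=O)ccc(OC)c1CC=C(C)C | intermediate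
18 | Z sodium enolate of 17 (formed in the flask) | [Na]O/C(=C\c1ccc(OC)c(CC=C(C)C)c1OCOC)N1[C@H](Cc2ccccc2)COC1=O | intermediate
19 | (R)-4-benzyl-3-{(2R)-3-[5-bromo-2-methoxy-4-(methoxymethoxy)phenyl]-2-[4-methoxy-2-(methoxymethoxy)-3-(3-methylbut-2-en-1-yl)phenyl]propanoyl}-1,3-oxazolidin-2-one | COc1cc(OCOC)c(Br)cc1C[C@H](c1ccc(OC)c(CC=C(C)C)c1OCOC)C(=O)N1[C@H](Cc2ccccc2)COC1=O | intermediate
20 | (2R)-3-[5-bromo-2-methoxy-4-(methoxymethoxy)phenyl]-2-[4-methoxy-2-(methoxymethoxy)-3-(3-methylbut-2-en-1-yl)phenyl]propan-1-ol | COc1cc(OCOC)c(Br)cc1C[C@H](c1ccc(OC)c(CC=C(C)C)c1OCOC)CO | intermediate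
21 | lithium (2R)-3-[2-methoxy-4-(methoxymethoxy)-5,6-didehydrophenyl]-2-[4-methoxy-2-(methoxymethoxy)-3-(3-methylbut-2-en-1-yl)phenyl]propan-1-olate, the C8≡C8a aryne (formed in the flask) | COC1=C(C[C@H](c2ccc(OC)c(CC=C(C)C)c2OCOC)CO[Li])C#CC(OCOC)=C1 | intermediate
22 | [(3R)-5-methoxy-7-(methoxymethoxy)-3-{4-methoxy-2-(methoxymethoxy)-3-(3-methylbut-2-en-1-yl)phenyl}chroman-8-yl]lithium (formed in the flask) | COc1cc(OCOC)c([Li])c2c1C[C@H](c1ccc(OC)c(CC=C(C)C)c1OCOC)CO2 | intermediate
23 | (3R)-5-methoxy-7-(methoxymethoxy)-3-[4-methoxy-2-(methoxymethoxy)-3-(3-methylbut-2-en-1-yl)phenyl]chromane | COc1cc(OCOC)cc2c1C[C@H](c1ccc(OC)c(CC=C(C)C)c1OCOC)CO2 | intermediate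
24 | (3R)-3-[2-hydroxy-4-methoxy-3-(3-methylbut-2-en-1-yl)phenyl]-5-methoxychroman-7-ol | COc1cc(O)cc2c1C[C@H](c1ccc(OC)c(CC=C(C)C)c1O)CO2 | target

Total step count: 12. Longest linear sequence: 9 steps (steps 4 to 12).

Steps most likely to fail

Step 11. The amide base may deprotonate the doubly activated benzylic-allylic CH2 of the prenyl group, moving the double bond into conjugation, or the amine may capture the aryne faster than the tethered alkoxide does. The fallback closes the same O1–C8a bond by ipso substitution at C8a under palladium catalysis, without a strong base; it sets out from imide 17 and comes back at 23. Commercial 2,4-dihydroxy-6-methoxybenzaldehyde F1 would be protected at the non-chelated 4-hydroxyl (MOMCl, K2CO3, acetone) to give 2-hydroxy-6-methoxy-4-(methoxymethoxy)benzaldehyde F2. Triflation (Tf2O, pyridine) would give 2-formyl-3-methoxy-5-(methoxymethoxy)phenyl trifluoromethanesulfonate F3, NaBH4 reduction the benzylic alcohol 2-(hydroxymethyl)-3-methoxy-5-(methoxymethoxy)phenyl trifluoromethanesulfonate F4, and the Appel reaction (CBr4, PPh3) the benzylic bromide 2-(bromomethyl)-3-methoxy-5-(methoxymethoxy)phenyl trifluoromethanesulfonate F5. Alkylation of the sodium enolate of 17 with it (NaN(SiMe3)2, THF, −78 °C) would give the triflate-bearing alkylated imide F6, and LiBH4 the triflate-bearing (R)-2,3-diarylpropan-1-ol F7. Intramolecular Buchwald–Hartwig-type etherification (Pd(OAc)2, 2-(di-tert-butylphosphino)-1,1'-binaphthyl, K3PO4, toluene, 80 °C) would then give 23.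

Step 9. The electron-rich benzylic bromide 4 may ionise and alkylate itself before it meets the enolate, or proton exchange at the acidic α-aryl position may erode the diastereomer ratio. The fallback sets the stereocentre by asymmetric hydrogenation instead; it sets out from acid 14 and aldehyde 2 and comes back at alcohol 20. Perkin condensation (Ac2O, Et3N, 110 °C) would give the (E)-2,3-diarylacrylic acid F8 with the two aryl groups cis. Carboxylate-directed asymmetric hydrogenation ([Rh(nbd)2]BF4 with a chiral ferrocenyl diphosphine, H2, MeOH, ligand enantiomer chosen for the R acid) would give the (R)-2,3-diarylpropanoic acid F9 without reducing the isolated trisubstituted alkene. LiAlH4 (THF, 0 °C) would then reduce it to 20.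

Step 6. The hindered, internally chelated aryllithium may open the epoxide slowly, so that the anion is lost by proton transfer or equilibrates to the prenyl CH2. The fallback uses a faster electrophile and a one-carbon extension; it sets out from 9 and comes back at 12. Lithiation as in step 6 and quenching with DMF would give 4-methoxy-2-(methoxymethoxy)-3-(3-methylbut-2-en-1-yl)benzaldehyde F10. Wittig methylenation (Ph3PCH3Br, KOt-Bu, THF) would give 1-ethenyl-4-methoxy-2-(methoxymethoxy)-3-(3-methylbut-2-en-1-yl)benzene F11. Hydroboration with 9-BBN, which prefers the terminal vinyl group over the trisubstituted prenyl alkene, followed by H2O2/NaOH would give 12.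

Further compounds
F1 | step 11 | 2,4-dihydroxy-6-methoxybenzaldehyde | COc1cc(O)cc(O)c1C=O
F2 | step 11 | 2-hydroxy-6-methoxy-4-(methoxymethoxy)benzaldehyde | COCOc1cc(O)c(C=O)c(OC)c1
F3 | step 11 | 2-formyl-3-methoxy-5-(methoxymethoxy)phenyl trifluoromethanesulfonate | COCOc1cc(OS(=O)(=O)C(F)(F)F)c(C=O)c(OC)c1
F4 | step 11 | 2-(hydroxymethyl)-3-methoxy-5-(methoxymethoxy)phenyl trifluoromethanesulfonate | COCOc1cc(OS(=O)(=O)C(F)(F)F)c(CO)c(OC)c1
F5 | step 11 | 2-(bromomethyl)-3-methoxy-5-(methoxymethoxy)phenyl trifluoromethanesulfonate | COCOc1cc(OS(=O)(=O)C(F)(F)F)c(CBr)c(OC)c1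
F6 | step 11 | (R)-4-benzyl-3-{(2R)-3-[2-methoxy-4-(methoxymethoxy)-6-(trifluoromethanesulfonyloxy)phenyl]-2-[4-methoxy-2-(methoxymethoxy)-3-(3-methylbut-2-en-1-yl)phenyl]propanoyl}-1,3-oxazolidin-2-one | COc1cc(OCOC)cc(OS(=O)(=O)C(F)(F)F)c1C[C@H](c1ccc(OC)c(CC=C(C)C)c1OCOC)C(=O)N1[C@H](Cc2ccccc2)COC1=O
F7 | step 11 | 2-{(2R)-3-hydroxy-2-[4-methoxy-2-(methoxymethoxy)-3-(3-methylbut-2-en-1-yl)phenyl]propyl}-3-methoxy-5-(methoxymethoxy)phenyl trifluoromethanesulfonate | COc1cc(OCOC)cc(OS(=O)(=O)C(F)(F)F)c1C[C@H](c1ccc(OC)c(CC=C(C)C)c1OCOC)CO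
F8 | step 9 | (E)-3-[5-bromo-2-methoxy-4-(methoxymethoxy)phenyl]-2-[4-methoxy-2-(methoxymethoxy)-3-(3-methylbut-2-en-1-yl)phenyl]prop-2-enoic acid | OC(=O)/C(c1ccc(OC)c(CC=C(C)C)c1OCOC)=C/c1cc(Br)c(OCOC)cc1OC
F9 | step 9 | (2R)-3-[5-bromo-2-methoxy-4-(methoxymethoxy)phenyl]-2-[4-methoxy-2-(methoxymethoxy)-3-(3-methylbut-2-en-1-yl)phenyl]propanoic acid | COc1cc(OCOC)c(Br)cc1C[C@H](c1ccc(OC)c(CC=C(C)C)c1OCOC)C(=O)O
F10 | step 6 | 4-methoxy-2-(methoxymethoxy)-3-(3-methylbut-2-en-1-yl)benzaldehyde | COCOc1c(C=O)ccc(OC)c1CC=C(C)C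
F11 | step 6 | 1-ethenyl-4-methoxy-2-(methoxymethoxy)-3-(3-methylbut-2-en-1-yl)benzene | COCOc1c(C=C)ccc(OC)c1CC=C(C)C
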